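**Plan**
- Cuts: after the three MOM ethers are removed, both bonds at the carbonyl carbon beside ring B are cut together, namely ring B C-1–C(=O) and C(=O)–CH2.
- Enabling feature: this carbonyl carbon carries only its oxygen, ring B and the central CH2, so it is a bare one-carbon unit that carbon monoxide can supply. The CH2 and the other carbonyl are the acetyl group of a ring A acetophenone.
- Partners: ring B comes from 4-iodophenol by ortho C-prenylation and MOM protection. Ring A comes from 4,6-dibromoresorcinol by bis-MOM protection and two successive bromine–lithium exchanges (prenyl bromide, then N-methoxy-N-methylacetamide).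
- Forward order: both benzene rings are bought and no ring is formed. The three-carbon chain is joined in one palladium-catalysed union of iodide, CO and enolate, and dilute acid then frees the three phenols.
- Stereochemistry: the target has no stereocentre and both olefins end in CMe2, so nothing needs to be controlled.

Key step: step 6

Assumption: the target is written as the diketo tautomer. In solution it will sit largely in the chelated enol form, which is the same compound.

**Step 1**
Reactants: 1 4-iodophenol; 2 prenyl bromide (1-bromo-3-methylbut-2-ene)
Product: 4 4-iodo-2-(3-methylbut-2-enyl)phenol, via sodium 4-iodophenolate 3 (not isolated)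
Conditions: NaH (1.05 equiv), toluene, 0 °C → rt; then 2 (1.0 equiv), rt
Reagents that add atoms: prenyl bromide (compound 2), CC(C)=CCBr
Why: Ortho C-alkylation of a phenolate under heterogeneous, non-polar conditions: the tight sodium ion pair in toluene blocks oxygen and iodine occupies the para carbon, so the allylic bromide is taken up in SN2 fashion at an ortho carbon and the dienone rearomatises by tautomerisation.

**Step 2**
Reactants: 4 4-iodo-2-(3-methylbut-2-enyl)phenol
Product: 5 4-iodo-1-(methoxymethoxy)-2-(3-methylbut-2-enyl)benzene
Conditions: MOMCl (1.5 equiv), iPr2NEt (2 equiv), CH2Cl2, 0 °C → rt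
Reagents that add atoms: chloromethyl methyl ether (MOMCl), COCCl
Why: Standard O-alkylation of a phenol with chloromethyl methyl ether under amine base (MOM acetal formation), run without acid or metal so that the aryl iodide and the prenyl olefin are untouched.

**Step 3**
Reactants: 6 4,6-dibromoresorcinol (4,6-dibromobenzene-1,3-diol)
Product: 7 1,5-dibromo-2,4-bis(methoxymethoxy)benzene
Conditions: MOMCl (3 equiv), iPr2NEt (4 equiv), CH2Cl2, 0 °C → rt
Reagents that add atoms: chloromethyl methyl ether (MOMCl), COCCl
Why: The same MOM acetal formation on both phenols gives acetals that withstand n-BuLi, the amide base and palladium, and whose oxygens assist the lithiations that follow.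

**Step 4**
Reactants: 7 1,5-dibromo-2,4-bis(methoxymethoxy)benzene; 2 prenyl bromide
Product: 9 1-bromo-2,4-bis(methoxymethoxy)-5-(3-methylbut-2-enyl)benzene, via aryllithium 8 (not isolated)
Conditions: n-BuLi (1.0 equiv), THF, −78 °C; then 2 (1.2 equiv), −78 → 0 °C
Reagents that add atoms: prenyl bromide (compound 2), CC(C)=CCBr
Why: Bromine–lithium exchange followed by SN2 allylation: 7 is symmetric, so either bromine gives the same aryllithium, which is held by the neighbouring OMOM oxygen, is electron rich enough to resist a second exchange at −78 °C, and attacks the unhindered CH2 end of the allylic bromide far faster than the 1-bromobutane formed alongside.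

**Step 5**
Reactants: 9 1-bromo-2,4-bis(methoxymethoxy)-5-(3-methylbut-2-enyl)benzene; 10 N-methoxy-N-methylacetamide
Product: 13 1-[2,4-bis(methoxymethoxy)-5-(3-methylbut-2-enyl)phenyl]ethanone, via aryllithium 11 (not isolated), via lithium hemiaminal adduct 12 (not isolated)
Conditions: n-BuLi (1.05 equiv), THF, −78 °C; then 10 (1.3 equiv), −78 → 0 °C; aq. NH4Cl
Reagents that add atoms: N-methoxy-N-methylacetamide (compound 10), CON(C)C(C)=O
Why: Bromine–lithium exchange and Weinreb ketone synthesis: the aryllithium adds once to the amide and the five-membered lithium chelate 12 survives until the quench, so no tertiary alcohol can form and the enolisable ketone never meets the organolithium.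

**Step 6**
Reactants: 5 4-iodo-1-(methoxymethoxy)-2-(3-methylbut-2-enyl)benzene; 13 1-[2,4-bis(methoxymethoxy)-5-(3-methylbut-2-enyl)phenyl]ethanone; 14 carbon monoxide
Product: 17 1-[2,4-bis(methoxymethoxy)-5-(3-methylbut-2-enyl)phenyl]-3-[4-(methoxymethoxy)-3-(3-methylbut-2-enyl)phenyl]propane-1,3-dione, via sodium enolate 15 (not isolated), via sodium diketonate 16 (not isolated)
Conditions: 13 (2.0 equiv, excess recovered), NaN(SiMe3)2 (2.0 equiv), THF, 0 °C → rt; then 5 (1.0 equiv), Pd(dba)2 (5 mol %), 1,3-bis(diphenylphosphino)propane (dppp, 5 mol %), CO (ca. 2 bar, sealed vessel), 80 °C; aq. NH4Cl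
Reagents that add atoms: carbon monoxide (compound 14), [C-]#[O+]
Why: Zerovalent palladium inserts into the C–I bond of 5, CO migrates into the aryl–palladium bond to give an aroyl complex of divalent palladium, sodium enolate 15 displaces iodide, and reductive elimination from the carbon-bound acyl(enolate) complex forges the C(=O)–CH2 bond. This is the known palladium-catalysed carbonylative α-arylation of aryl methyl ketones with aryl iodides, applied here to two new partners. No ring closes and no stereocentre is created. Carbonylation must outrun direct α-arylation, and this is secured by the fast-reacting iodide, the CO overpressure and the chelating bisphosphine, which slows aryl–enolate reductive elimination relative to CO insertion. C-acylation and mono-acylation are secured because 13 has one enolisable methyl group, because any enol ester formed is itself an acyl donor towards 15, and because a second equivalent of 15 at once converts the product into the inert chelated diketonate 16, leaving no free amide base under CO. The iodine-bearing carbon of 5 is flanked by two hydrogens, its prenyl group sits meta so the aroylpalladium cannot reach that olefin, and trisubstituted olefins and MOM acetals are inert to the catalyst and the enolate.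

**Step 7**
Reactants: 17 1-[2,4-bis(methoxymethoxy)-5-(3-methylbut-2-enyl)phenyl]-3-[4-(methoxymethoxy)-3-(3-methylbut-2-enyl)phenyl]propane-1,3-dione
Product: 18 glycyrdione A, 1-[2,4-dihydroxy-5-(3-methylbut-2-enyl)phenyl]-3-[4-hydroxy-3-(3-methylbut-2-enyl)phenyl]propane-1,3-dione
Conditions: dilute HCl (3 M aq., catalytic) in MeOH, 25–40 °C
Reagents that add atoms: none
Why: Acid-catalysed transacetalisation of the three aryl MOM acetals with methanol, a standard unmasking of prenylated polyphenols, is kept dilute and near room temperature so that protonation of the trisubstituted olefins and cyclodehydration of the 2-hydroxyaryl diketone stay slow relative to acetal cleavage.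

**Compound list**
1 | 4-iodophenol | Oc1ccc(I)cc1 | starting material
2 | prenyl bromide (1-bromo-3-methylbut-2-ene) | CC(C)=CCBr | starting material
3 | sodium 4-iodophenolate | [Na+].[O-]c1ccc(I)cc1 | intermediate
4 | 4-iodo-2-(3-methylbut-2-enyl)phenol | CC(C)=CCc1cc(I)ccc1O | intermediate
5 | 4-iodo-1-(methoxymethoxy)-2-(3-methylbut-2-enyl)benzene | COCOc1ccc(I)cc1CC=C(C)C | intermediate
6 | 4,6-dibromoresorcinol | Oc1cc(O)c(Br)cc1Br | starting material
7 | 1,5-dibromo-2,4-bis(methoxymethoxy)benzene | COCOc1cc(OCOC)c(Br)cc1Br | intermediate
8 | [5-bromo-2,4-bis(methoxymethoxy)phenyl]lithium | [Li]c1cc(Br)c(OCOC)cc1OCOC | intermediate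
9 | 1-bromo-2,4-bis(methoxymethoxy)-5-(3-methylbut-2-enyl)benzene | COCOc1cc(OCOC)c(CC=C(C)C)cc1Br | intermediate
10 | N-methoxy-N-methylacetamide | CON(C)C(C)=O | starting material
11 | [2,4-bis(methoxymethoxy)-5-(3-methylbut-2-enyl)phenyl]lithium | [Li]c1cc(CC=C(C)C)c(OCOC)cc1OCOC | intermediate
12 | lithium 1-[2,4-bis(methoxymethoxy)-5-(3-methylbut-2-enyl)phenyl]-1-[methoxy(methyl)amino]ethanolate (racemic; the centre vanishes on collapse) | CON(C)C(C)(O[Li])c1cc(CC=C(C)C)c(OCOC)cc1OCOC | intermediate
13 | 1-[2,4-bis(methoxymethoxy)-5-(3-methylbut-2-enyl)phenyl]ethanone | CC(=O)c1cc(CC=C(C)C)c(OCOC)cc1OCOC | intermediate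
14 | carbon monoxide | [C-]#[O+] | starting material
15 | sodium 1-[2,4-bis(methoxymethoxy)-5-(3-methylbut-2-enyl)phenyl]ethenolate | [Na+].[O-]C(=C)c1cc(CC=C(C)C)c(OCOC)cc1OCOC | intermediate
16 | sodium (Z)-enolate of 17 (chelated diketonate, one resonance form drawn) | [Na+].[O-]/C(=C\C(=O)c1ccc(OCOC)c(CC=C(C)C)c1)c1cc(CC=C(C)C)c(OCOC)cc1OCOC | intermediate
17 | 1-[2,4-bis(methoxymethoxy)-5-(3-methylbut-2-enyl)phenyl]-3-[4-(methoxymethoxy)-3-(3-methylbut-2-enyl)phenyl]propane-1,3-dione | COCOc1ccc(C(=O)CC(=O)c2cc(CC=C(C)C)c(OCOC)cc2OCOC)cc1CC=C(C)C | intermediate
18 | glycyrdione A | CC(C)=CCc1cc(C(=O)CC(=O)c2cc(CC=C(C)C)c(O)cc2O)ccc1O | target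

**Total step count:** 7.
**Longest linear sequence:** 5 steps (steps 3, 4, 5, 6 and 7, starting from 6).

**Steps most likely to fail**

Step 6.
- What may go wrong: CO uptake may lose to direct α-arylation, the enolate may be acylated on oxygen, the catalyst may stall under CO, or the product may suffer retro-Claisen cleavage at 80 °C.
- Fallback: the union is split into two known two-component reactions that use the same CO carbon. It sets out from 5, which is methoxycarbonylated (PdCl2(PPh3)2, Et3N, CO, MeOH, 60 °C) to methyl 4-(methoxymethoxy)-3-(3-methylbut-2-enyl)benzoate F1. A crossed Claisen condensation of F1 with sodium enolate 15 (from 13 and NaN(SiMe3)2, THF, reflux) then passes through diketonate 16. It rejoins the route at 17 after an aqueous NH4Cl quench.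

Step 7.
- What may go wrong: protonation of a prenyl olefin followed by ring closure onto the neighbouring free phenol, and acid-driven cyclodehydration of the 2-hydroxyaryl diketone, may compete with cleavage of the last acetal.
- Fallback: the fallback avoids Brønsted acid by exchanging the protecting groups first. It sets out from 17, where Me3SiOTf and 2,2'-bipyridyl in MeCN at 0 °C convert the three aryl MOM ethers into silyl ethers. This gives 1-[5-(3-methylbut-2-enyl)-2,4-bis(trimethylsilyloxy)phenyl]-3-[3-(3-methylbut-2-enyl)-4-(trimethylsilyloxy)phenyl]propane-1,3-dione F2. Water added to the same flask hydrolyses F2 at near-neutral pH, and the route is rejoined at 18.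

Step 1.
- What may go wrong: alkylation at oxygen and a second alkylation at the other ortho carbon may compete with mono ortho C-alkylation.
- Fallback: the oxygen is alkylated on purpose and the prenyl group is then moved. It sets out from 1, where K2CO3 and 2 in refluxing acetone give 1-iodo-4-(3-methylbut-2-enyloxy)benzene F3. An acid-washed aluminosilicate clay (montmorillonite K10, CH2Cl2, 0 °C → rt) promotes the known [1,3] shift of aryl prenyl ethers. With the para carbon blocked, the shift can only deliver the group to the ortho carbon, and the route is rejoined at 4.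

**Further compounds**
F1 | step 6 | methyl 4-(methoxymethoxy)-3-(3-methylbut-2-enyl)benzoate | COCOc1ccc(C(=O)OC)cc1CC=C(C)C
F2 | step 7 | 1-[5-(3-methylbut-2-enyl)-2,4-bis(trimethylsilyloxy)phenyl]-3-[3-(3-methylbut-2-enyl)-4-(trimethylsilyloxy)phenyl]propane-1,3-dione | CC(C)=CCc1cc(C(=O)CC(=O)c2cc(CC=C(C)C)c(O[Si](C)(C)C)cc2O[Si](C)(C)C)ccc1O[Si](C)(C)C
F3 | step 1 | 1-iodo-4-(3-methylbut-2-enyloxy)benzene | CC(C)=CCOc1ccc(I)cc1
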